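## Retrosynthetic overview

1. The target (28) ⇐ seco aryl bromide 27: the aryl C–O bond of the 13-membered para-cyclophane is closed last, by visible-light nickel/iridium etherification.
2. 27 ⇐ tricyclic β-ketoamide 21 + bromoketone 25: C-alkylation, then spontaneous closure of the hemiaminal lactam ring.
3. 21 ⇐ triene enoate 17: one intramolecular Diels–Alder reaction builds rings B and C together onto ring A.
4. 17 ⇐ enone 7 + ethyl (E)-4-oxobut-2-enoate 8: reductive syn-aldol, then homologation of the ring ketone to the (1E,3Z)-hexatrienyl arm.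
5. Ring A ⇐ (R)-pulegone 1, the only purchased stereocentre. Ring order: A (bought), B + C (one step), lactam, macrocycle.

Assumption: the hemiaminal carbon and the carbon between the ketone and the lactam carbonyl are labile (ring–chain tautomerism, enolisation) and are taken to settle, once the cyclophane is closed, in the natural configuration as the thermodynamic one.

Ring-fusion descriptors (α/β) for the tricyclic compounds use fluorene numbering; the absolute configuration is fixed by the SMILES in the compound list.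

## Route

Step 1
Reactants: 1 (R)-(+)-pulegone
Product: 2 pulegone oxide [(6R)-2,2,6-trimethyl-1-oxaspiro[2.5]octan-4-one; both spiro epimers]
Conditions: 30% H2O2, LiOH, MeOH, 0 °C to rt
Reagents that add atoms: hydrogen peroxide (OO)
Why: Weitz–Scheffer nucleophilic epoxidation of the enone; the epoxide carbons are lost or flattened later, so only the untouched methyl stereocentre matters.

Step 2
Reactants: 2 pulegone oxide
Product: 3 (5R)-5-methyl-2-(phenylsulfanyl)cyclohexan-1-one (cis/trans mixture)
Conditions: PhSH, NaH (cat.), THF, reflux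
Reagents that add atoms: thiophenol (Sc1ccccc1)
Why: thiolate opens the epoxy ketone at the α-carbon and the resulting β-alkoxide fragments by retro-aldol loss of acetone, leaving sulfur on the α-carbon remote from the methyl group.

Step 3
Reactants: 3 (5R)-5-methyl-2-(phenylsulfanyl)cyclohexan-1-one
Product: 5 (R)-5-methylcyclohex-2-en-1-one, via sulfoxide 4 (not isolated)
Conditions: NaIO4, MeOH/H2O, 0 °C; then toluene, 110 °C
Reagents that add atoms: none
Why: sulfide oxidation and thermal sulfoxide syn-elimination can only take the ring β-hydrogen, so the enone forms regiospecifically on the side away from the stereocentre.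

Step 4
Reactants: 5 (R)-5-methylcyclohex-2-en-1-one
Product: 7 (R)-3,5-dimethylcyclohex-2-en-1-one, via silyl enol ether 6 (not isolated)
Conditions: MeMgBr, CuBr·SMe2 (5 mol %), TMSCl, THF, −78 °C; then Pd(OAc)2, MeCN, rt
Reagents that add atoms: methylmagnesium bromide (C[Mg]Br)
Why: copper-catalysed conjugate methylation with silyl trapping and Saegusa–Ito dehydrogenation returns the enone with the new methyl on an sp2 carbon, so the trans selectivity of the addition is erased and the pulegone centre is kept.

Step 5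
Reactants: 7 (R)-3,5-dimethylcyclohex-2-en-1-one; 8 ethyl (E)-4-oxobut-2-enoate
Product: 11 ethyl (2E,4R)-4-[(1S,2S,4R)-2,4-dimethyl-6-oxocyclohexyl]-4-hydroxybut-2-enoate, via lithium enolate 9 (not isolated), via titanium enolate 10 (not isolated)
Conditions: Li, NH3(l), t-BuOH (1 equiv), THF, −78 °C; evaporate NH3; ClTi(OiPr)3, THF, −78 °C; then 8, −78 °C; aq. NH4Cl
Reagents that add atoms: none
Why: Stork-type dissolving-metal reduction protonates the β-carbon axially (new methyl cis to the resident one) and gives the regiodefined enolate; its triisopropoxytitanium enolate adds to the aldehyde anti to the adjacent methyl group through a closed syn-selective aldol transition state, setting three stereocentres from the pulegone one.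

Step 6
Reactants: 11 aldol adduct
Product: 12 ethyl (2E,4R)-4-[(tert-butyldimethylsilyl)oxy]-4-[(1S,2S,4R)-2,4-dimethyl-6-oxocyclohexyl]but-2-enoate
Conditions: TBSOTf, 2,6-lutidine, CH2Cl2, −78 °C
Reagents that add atoms: tert-butyldimethylsilyl triflate (CC(C)(C)[Si](C)(C)OS(=O)(=O)C(F)(F)F)
Why: low-temperature silylation protects the β-hydroxy ketone against retro-aldol cleavage and later oxa-Michael addition without touching any stereocentre.

Step 7
Reactants: 12 silyl ether ketone
Product: 14 ethyl (2E,4R)-4-[(tert-butyldimethylsilyl)oxy]-4-[(1R,2R,4R,6S)-2-formyl-4,6-dimethylcyclohexyl]but-2-enoate, via methyl enol ether 13 (not isolated)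
Conditions: (MeOCH2)PPh3Cl, KN(SiMe3)2, THF, 0 °C to rt; then 1 M HCl, THF, 0 °C to rt
Reagents that add atoms: (methoxymethyl)triphenylphosphonium chloride (COC[P+](c1ccccc1)(c1ccccc1)c1ccccc1.[Cl-]); water (O)
Why: Wittig methoxymethylenation and enol ether hydrolysis homologate the ketone by one carbon, and the new formyl-bearing centre equilibrates through its enol to the all-equatorial isomer (formyl trans to the side chain, cis to both methyls).

Step 8
Reactants: 14 aldehyde
Product: 15 ethyl (2E,4R)-4-[(tert-butyldimethylsilyl)oxy]-4-{(1R,2S,4R,6S)-2,4-dimethyl-6-[(1E)-3-oxoprop-1-en-1-yl]cyclohexyl}but-2-enoate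
Conditions: Ph3P=CHCHO, toluene, 80 °C
Reagents that add atoms: (triphenylphosphoranylidene)acetaldehyde (O=CC=P(c1ccccc1)(c1ccccc1)c1ccccc1)
Why: Wittig olefination with a stabilised ylide gives the (E)-enal selectively and leaves the hindered enoate alone.

Step 9
Reactants: 15 enal
Product: 17 ethyl (2E,4R)-4-[(tert-butyldimethylsilyl)oxy]-4-{(1R,2S,4R,6S)-2-[(1E,3Z)-hexa-1,3,5-trien-1-yl]-4,6-dimethylcyclohexyl}but-2-enoate, via titanium β-oxido phosphine adduct 16 (not isolated)
Conditions: allyldiphenylphosphine, t-BuLi, THF, −78 °C; Ti(OiPr)4, −78 °C; then 15, −78 to 0 °C; then MeI, rt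
Reagents that add atoms: allyldiphenylphosphine (C=CCP(c1ccccc1)c1ccccc1)
Why: Yamamoto (Z)-dienylation (a Horner–Wittig-type olefination): the titanated α-phosphinoallyl anion adds 1,2 to the aldehyde with erythro selectivity, and P-methylation followed by syn elimination of the phosphine oxide gives the terminal (Z)-diene.

Step 10
Reactants: 17 (E,Z)-triene enoate
Product: 18 ethyl 9-[(tert-butyldimethylsilyl)oxy]-6,8-dimethyl-2-vinyl-2,4a,4b,5,6,7,8,8a,9,9a-decahydro-1H-fluorene-1-carboxylate (1α-CO2Et; 2β-vinyl; 4aβ-H; 4bα-H; 6β-Me; 8β-Me; 8aβ-H; 9β-OTBS; 9aα-H)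
Conditions: Me2AlCl (2 equiv), CH2Cl2, −78 to −20 °C
Reagents that add atoms: none
Why: Lewis-acid-promoted intramolecular Diels–Alder reaction: both arms are equatorial on the ring A chair, the diene reacts in its allylic-strain-minimised rotamer and the ester sits endo, giving the trans-anti-trans ring fusions, while the (Z)-vinyl group on the inside of the diene ends up trans to the ester; four stereocentres are set under substrate control.

Step 11
Reactants: 18 tricyclic ester
Product: 20 3-[9-hydroxy-6,8-dimethyl-2-vinyl-2,4a,4b,5,6,7,8,8a,9,9a-decahydro-1H-fluoren-1-yl]-3-oxopropanenitrile (configuration as 18; 9β-OH), via silyl β-ketonitrile 19 (not isolated)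
Conditions: MeCN, n-BuLi, THF, −78 °C; add 18, −78 to −20 °C; AcOH; then HF·pyridine, THF, 0 °C to rt
Reagents that add atoms: acetonitrile (CC#N)
Why: Claisen-type acylation of lithiated acetonitrile stops at the β-ketonitrile enolate (no over-addition; the α-centre stays equatorial), and fluoride then removes the silyl group.

Step 12
Reactants: 20 hydroxy β-ketonitrile
Product: 21 3-[9-hydroxy-6,8-dimethyl-2-vinyl-2,4a,4b,5,6,7,8,8a,9,9a-decahydro-1H-fluoren-1-yl]-3-oxopropanamide
Conditions: [PtH{(PMe2O)2H}(PMe2OH)] (2 mol %), EtOH/H2O, 80 °C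
Reagents that add atoms: water (O)
Why: neutral platinum-catalysed nitrile hydration (Ghaffar–Parkins) gives the primary β-ketoamide without epimerisation, retro-Claisen cleavage or alkene migration.

Step 13
Reactants: 22 4-bromophenylacetic acid
Product: 25 1-bromo-3-(4-bromophenyl)propan-2-one, via acid chloride 23 (not isolated), via diazoketone 24 (not isolated)
Conditions: (COCl)2, DMF (cat.), CH2Cl2, rt; TMSCHN2, MeCN/THF, 0 °C; then 48% HBr, 0 °C
Reagents that add atoms: (trimethylsilyl)diazomethane (C[Si](C)(C)C=[N+]=[N-]); hydrogen bromide (Br)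
Why: Arndt–Eistert-type acylation of the diazoalkane and protonolysis of the diazoketone with HBr give the bromomethyl ketone; no stereocentre is involved.

Step 14
Reactants: 21 β-ketoamide; 25 1-bromo-3-(4-bromophenyl)propan-2-one
Product: 27 5-(4-bromobenzyl)-5-hydroxy-3-{[9-hydroxy-6,8-dimethyl-2-vinyl-2,4a,4b,5,6,7,8,8a,9,9a-decahydro-1H-fluoren-1-yl]carbonyl}pyrrolidin-2-one (equilibrating epimers at lactam C3 and C5), via open-chain diketo amide 26 (not isolated)
Conditions: K2CO3, acetone, rt
Reagents that add atoms: none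
Why: the soft β-ketoamide enolate is C-alkylated by the α-bromoketone (SN2) and the primary amide then adds to the new ketone (ring–chain tautomerism) to give the 5-hydroxy-γ-lactam; its two new centres stay labile and are fixed only in the macrocycle.

Step 15
Reactants: 27 seco aryl bromide
Product: 28 target
Conditions: Ir[dF(CF3)ppy]2(dtbbpy)PF6 (2 mol %), NiCl2·DME (10 mol %), dtbbpy (10 mol %), quinuclidine (10 mol %), K2CO3, MeCN (1 mM), 450 nm LEDs, 25 °C
Reagents that add atoms: none
Why: Proposed new method: a visible-light nickel/iridium C(sp2)–O coupling used as a macrocyclisation to close a strained 13-membered para-cyclophane from a hindered secondary cyclopentanol; the aryl bromide adds oxidatively to zerovalent nickel, the alkoxide binds to the resulting divalent aryl nickel, and photo-oxidation by the excited iridium complex gives a trivalent nickel aryl alkoxide whose fast reductive elimination can pay for the ring strain at room temperature, so the hemiaminal is not exposed to Ullmann temperatures; the bond forms at oxygen, so the carbinol configuration is retained, and the two labile lactam centres then settle in the natural configuration; the closest known reactions are the intermolecular nickel/photoredox etherification of aryl bromides with alcohols and copper-mediated Ullmann macroetherification.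

## Compound list

1 | (R)-(+)-pulegone | C[C@@H]1CCC(=C(C)C)C(=O)C1 | starting material
2 | pulegone oxide (both spiro epimers) | C[C@@H]1CCC2(OC2(C)C)C(=O)C1 | intermediate
3 | (5R)-5-methyl-2-(phenylsulfanyl)cyclohexan-1-one | C[C@@H]1CCC(Sc2ccccc2)C(=O)C1 | intermediate
4 | (5R)-5-methyl-2-(phenylsulfinyl)cyclohexan-1-one (not isolated) | C[C@@H]1CCC(S(=O)c2ccccc2)C(=O)C1 | intermediate
5 | (R)-5-methylcyclohex-2-en-1-one | C[C@@H]1CC=CC(=O)C1 | intermediate
6 | (5R)-trans-3,5-dimethyl-1-(trimethylsilyloxy)cyclohex-1-ene (not isolated) | C[C@@H]1C[C@@H](C)C=C(O[Si](C)(C)C)C1 | intermediate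
7 | (R)-3,5-dimethylcyclohex-2-en-1-one | C[C@@H]1CC(C)=CC(=O)C1 | intermediate
8 | ethyl (E)-4-oxobut-2-enoate | CCOC(=O)/C=C/C=O | starting material
9 | lithium cis-3,5-dimethylcyclohex-1-en-1-olate (not isolated) | [Li+].C[C@@H]1C[C@H](C)C=C([O-])C1 | intermediate
10 | triisopropoxytitanium cis-3,5-dimethylcyclohex-1-en-1-olate (not isolated) | C[C@@H]1C[C@H](C)C=C(O[Ti](OC(C)C)(OC(C)C)OC(C)C)C1 | intermediate
11 | ethyl (2E,4R)-4-[(1S,2S,4R)-2,4-dimethyl-6-oxocyclohexyl]-4-hydroxybut-2-enoate | CCOC(=O)/C=C/[C@@H](O)[C@@H]1[C@@H](C)C[C@@H](C)CC1=O | intermediate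
12 | ethyl (2E,4R)-4-[(tert-butyldimethylsilyl)oxy]-4-[(1S,2S,4R)-2,4-dimethyl-6-oxocyclohexyl]but-2-enoate | CCOC(=O)/C=C/[C@@H](O[Si](C)(C)C(C)(C)C)[C@@H]1[C@@H](C)C[C@@H](C)CC1=O | intermediate
13 | methyl enol ether of 12 (ring C=CH–OMe; E/Z mixture; not isolated) | CCOC(=O)/C=C/[C@@H](O[Si](C)(C)C(C)(C)C)[C@@H]1[C@@H](C)C[C@@H](C)CC1=COC | intermediate
14 | ethyl (2E,4R)-4-[(tert-butyldimethylsilyl)oxy]-4-[(1R,2R,4R,6S)-2-formyl-4,6-dimethylcyclohexyl]but-2-enoate | CCOC(=O)/C=C/[C@@H](O[Si](C)(C)C(C)(C)C)[C@@H]1[C@@H](C)C[C@@H](C)C[C@H]1C=O | intermediate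
15 | ethyl (2E,4R)-4-[(tert-butyldimethylsilyl)oxy]-4-{(1R,2S,4R,6S)-2,4-dimethyl-6-[(1E)-3-oxoprop-1-en-1-yl]cyclohexyl}but-2-enoate | CCOC(=O)/C=C/[C@@H](O[Si](C)(C)C(C)(C)C)[C@@H]1[C@@H](C)C[C@@H](C)C[C@H]1/C=C/C=O | intermediate
16 | titanium β-oxido phosphine adduct of 15 (erythro; one of two erythro isomers drawn; not isolated) | CCOC(=O)/C=C/[C@@H](O[Si](C)(C)C(C)(C)C)[C@@H]1[C@@H](C)C[C@@H](C)C[C@H]1/C=C/[C@@H](O[Ti](OC(C)C)(OC(C)C)OC(C)C)[C@@H](P(c2ccccc2)c2ccccc2)C=C | intermediate
17 | ethyl (2E,4R)-4-[(tert-butyldimethylsilyl)oxy]-4-{(1R,2S,4R,6S)-2-[(1E,3Z)-hexa-1,3,5-trien-1-yl]-4,6-dimethylcyclohexyl}but-2-enoate | CCOC(=O)/C=C/[C@@H](O[Si](C)(C)C(C)(C)C)[C@@H]1[C@@H](C)C[C@@H](C)C[C@H]1/C=C/C=C\C=C | intermediate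
18 | ethyl 9-[(tert-butyldimethylsilyl)oxy]-6,8-dimethyl-2-vinyl-2,4a,4b,5,6,7,8,8a,9,9a-decahydro-1H-fluorene-1-carboxylate (1α-CO2Et; 2β-vinyl; 4aβ-H; 4bα-H; 6β-Me; 8β-Me; 8aβ-H; 9β-OTBS; 9aα-H) | C=C[C@@H]1C=C[C@H]2[C@@H]3C[C@H](C)C[C@H](C)[C@H]3[C@H](O[Si](C)(C)C(C)(C)C)[C@@H]2[C@H]1C(=O)OCC | intermediate
19 | silyl β-ketonitrile (18 with COCH2CN in place of CO2Et; not isolated) | C=C[C@@H]1C=C[C@H]2[C@@H]3C[C@H](C)C[C@H](C)[C@H]3[C@H](O[Si](C)(C)C(C)(C)C)[C@@H]2[C@H]1C(=O)CC#N | intermediate
20 | hydroxy β-ketonitrile (9β-OH; 1α-COCH2CN) | C=C[C@@H]1C=C[C@H]2[C@@H]3C[C@H](C)C[C@H](C)[C@H]3[C@H](O)[C@@H]2[C@H]1C(=O)CC#N | intermediate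
21 | hydroxy β-ketoamide (9β-OH; 1α-COCH2CONH2) | C=C[C@@H]1C=C[C@H]2[C@@H]3C[C@H](C)C[C@H](C)[C@H]3[C@H](O)[C@@H]2[C@H]1C(=O)CC(N)=O | intermediate
22 | 4-bromophenylacetic acid | OC(=O)Cc1ccc(Br)cc1 | starting material
23 | 4-bromophenylacetyl chloride (not isolated) | ClC(=O)Cc1ccc(Br)cc1 | intermediate
24 | 1-(4-bromophenyl)-3-diazopropan-2-one (not isolated) | [N-]=[N+]=CC(=O)Cc1ccc(Br)cc1 | intermediate
25 | 1-bromo-3-(4-bromophenyl)propan-2-one | BrCC(=O)Cc1ccc(Br)cc1 | intermediate
26 | open-chain diketo amide (C-alkylated 21; epimers at the new centre; not isolated) | C=C[C@@H]1C=C[C@H]2[C@@H]3C[C@H](C)C[C@H](C)[C@H]3[C@H](O)[C@@H]2[C@H]1C(=O)C(C(N)=O)CC(=O)Cc1ccc(Br)cc1 | intermediate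
27 | seco hydroxy lactam: 3-acyl-5-(4-bromobenzyl)-5-hydroxypyrrolidin-2-one on the tricycle (lactam C3 and C5 equilibrating) | C=C[C@@H]1C=C[C@H]2[C@@H]3C[C@H](C)C[C@H](C)[C@H]3[C@H](O)[C@@H]2[C@H]1C(=O)C1CC(O)(Cc2ccc(Br)cc2)NC1=O | intermediate
28 | target | C=C[C@@H]1C=C[C@H]2[C@@H]3C[C@H](C)C[C@H](C)[C@H]3[C@@H]3Oc4ccc(cc4)C[C@@]4(O)C[C@H](C(=O)N4)C(=O)[C@@H]1[C@H]23 | target

## Step count and risks

Total step count: 15. Longest linear sequence: 14 (steps 1–12, 14 and 15, from 1 to 28); step 13 makes the side fragment 25.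

The three steps most likely to fail:

Step 15 (the new macrocyclisation). The ring is strained, the alcohol is hindered, and the γ-hydroxy ketone can rest as a cyclic hemiketal that must reopen; the β-dicarbonyl unit may also bind nickel. The fallback closes the ring thermally with copper and builds the lactam afterwards. It sets out from 20, which is C-alkylated with 25 (K2CO3, acetone) to the open-chain bromo diketo nitrile F1. A copper-catalysed Ullmann etherification (CuI, 3,4,7,8-tetramethyl-1,10-phenanthroline, Cs2CO3, toluene, 110 °C, 1 mM) closes the aryl ether to the macrocyclic β-ketonitrile F2. Hydration with [PtH{(PMe2O)2H}(PMe2OH)] gives the macrocyclic diketo amide F3, which closes to the hemiaminal lactam and so comes back to the route at 28.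

Step 10 (Diels–Alder reaction of the (Z)-substituted triene). The (Z)-triene is a sluggish diene and can be lost to Lewis-acid oligomerisation, 1,7-hydrogen shift or electrocyclisation, and the enoate is only a moderate dienophile. The fallback changes the dienophile instead of the promoter. It sets out from 17, which is treated with LiCH2CN (THF, −78 °C) to give the (E)-trienone β-ketonitrile F4. Its ketone-activated double bond undergoes the intramolecular Diels–Alder reaction thermally (toluene, 25–40 °C) through the same endo transition state, and the product is 19, where the route is rejoined before the HF·pyridine treatment of step 11.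

Step 5 (one-pot reductive syn-aldol). The enolate may equilibrate after the ammonia is removed, the oxo-enoate may suffer conjugate addition, and the syn selectivity rests on the titanium enolate. The fallback separates enolate formation from an open-transition-state aldol. It sets out from 7: Li/NH3/t-BuOH reduction and trapping with TMSCl/Et3N gives the isolable cis trimethylsilyl enol ether F5. A fluoride-triggered aldol with 8 (tris(dimethylamino)sulfonium difluorotrimethylsilicate, cat., THF, −78 °C), which is syn-selective for cyclic enol silanes, gives the silylated syn aldol F6. Citric acid in MeOH removes the silyl group, and the route is rejoined at 11.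

Further compounds
F1 | step 15 | open-chain bromo diketo nitrile (20 C-alkylated with 25; epimers at the nitrile carbon) | C=C[C@@H]1C=C[C@H]2[C@@H]3C[C@H](C)C[C@H](C)[C@H]3[C@H](O)[C@@H]2[C@H]1C(=O)C(C#N)CC(=O)Cc1ccc(Br)cc1
F2 | step 15 | macrocyclic β-ketonitrile (13-membered aryl ether closed; nitrile in place of the lactam) | C=C[C@@H]1C=C[C@H]2[C@@H]3C[C@H](C)C[C@H](C)[C@H]3[C@@H]3Oc4ccc(cc4)CC(=O)CC(C#N)C(=O)[C@@H]1[C@H]23
F3 | step 15 | macrocyclic diketo amide (open form of 28) | C=C[C@@H]1C=C[C@H]2[C@@H]3C[C@H](C)C[C@H](C)[C@H]3[C@@H]3Oc4ccc(cc4)CC(=O)CC(C(N)=O)C(=O)[C@@H]1[C@H]23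
F4 | step 10 | (E)-trienone β-ketonitrile (17 with COCH2CN in place of CO2Et) | N#CCC(=O)/C=C/[C@@H](O[Si](C)(C)C(C)(C)C)[C@@H]1[C@@H](C)C[C@@H](C)C[C@H]1/C=C/C=C\C=C
F5 | step 5 | (5R)-cis-3,5-dimethyl-1-(trimethylsilyloxy)cyclohex-1-ene | C[C@@H]1C[C@H](C)C=C(O[Si](C)(C)C)C1
F6 | step 5 | trimethylsilyl ether of 11 | CCOC(=O)/C=C/[C@@H](O[Si](C)(C)C)[C@@H]1[C@@H](C)C[C@@H](C)CC1=O
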